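## Structural features

The target, (2S)-7-hydroxy-2-(4-methoxy-3,5-diprenylphenyl)chroman-4-one, is a flavanone. Aromatic ring A is fused along C4a–C8a to the dihydropyranone ring C (O1, C2, C3, C4=O), and C2 carries ring B, a 4-methoxyphenyl group flanked by two prenyl chains. Ring A has a single free phenol at C7, meta to O1 and para to C4a, and only hydrogen at C5, C6 and C8. The only stereocentre is C2 (S): it is benzylic, bears O1 and lies β to the ketone, with no neighbouring stereocentre. Deprotonation at C3 opens ring C by E1cB loss of O1 (chalcone formation), so base must be avoided once C2 is set, as must acid strong enough to ionize the benzylic C2–O bond. The two trisubstituted prenyl alkenes are the fragile groups: sulfenyl halides, halonium sources, peracids, strong protic acid and hydrogenation all attack them. The real difficulty is therefore to assemble the aryl ketone and aryl ether of ring C around a labile C2 while two nucleophilic alkenes are carried along. The key step uses the fact that the C4a=C8a bond of ring A is also the enone C=C of a 2,3-dihydropyran-4-one, and that C5–C8 with oxygen on C7 map onto a 1-alkoxy-3-siloxy diene. Ring A can thus be grown on an already chiral ring C without touching any bond to C2.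

## Logic of the disconnections

18 from 17, and 17 from 13 + 14: the O–Si bond is cut first, then C8–C8a and C4a–C5, with formal return of benzenesulfenic acid and methanol. This removes the whole of ring A and leaves the monocyclic 13, whose single stereocentre is already the one required. The forward step must be regioselective (oxygen at C7) and free of base, which is why the activating group on C4a is a sulfoxide that leaves by thermal syn-elimination.

13 from 10 + 11: the O1–C6 and C5=C6 bonds of the pyranone (C6 becomes C8a) are cut, so that the one-carbon unit 11 is inserted between the carbinol oxygen and the sulfinyl-bearing methylene. Sulfur then arrives inside the chain at the sulfoxide level. This avoids electrophilic sulfenylation of a preformed ring with a sulfenyl halide and any later oxidation, both of which would endanger the prenyl alkenes. The forward step needs a ring closure under weakly acidic conditions that keeps the carbinol C–O bond.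

10 from 8 + 9: the acyl–CH2S bond is cut. The gain is a commercial sulfoxide and a simple β-hydroxy thioester; the demand is an excess of carbanion at low temperature, because the hydroxyl and the product both consume base.

8 from 4 + 6: the C2–C3 bond is cut, and this is where the stereocentre is created under catalyst control. The forward step must deliver the nucleophile to the Si face of 4. A hetero-Diels–Alder reaction of 4 with 14 would reach the ring more directly and is kept as a fallback, but it needs Lewis-acid catalysis (hydrogen-bond-donor diol catalysts are established for 1-amino-3-siloxy dienes, not for 14). It would also leave sulfur to be introduced at C5 in the presence of the prenyl groups.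

6 from 5: the O–Si bond is cut; the silyl ketene thioacetal is made in one operation from the thioester.

4 from 2 + 3: both aryl–CH2 bonds are cut, so that the two prenyl groups come from one double cross-coupling. The forward step must transfer the allyl unit through its unsubstituted carbon at two hindered positions.

2 from 1: the O–CH3 bond is cut; the methyl ether is the spectator group of the target and is installed first.

## Other disconnections considered

Alternative 1: The cut removes O1–C8a and C4–C4a together. In the forward step, fluoride releases a chloro-substituted aryne from the ortho-silylaryl triflate A3 in the presence of the alkoxide of the hydroxy ester A2. Oxygen adds at the aryne carbon remote from chlorine, and the aryl anion, stabilized next to chlorine, acylates itself on the ester to give A1.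
- In its favour: it is more convergent than the chosen plan, since two elaborate fragments meet in the ring-forming step. The C2–O bond is not broken, and the chlorine gives regiocontrol that equals the polarization control of step 7.
- Against it here: an aliphatic alkoxide is a modest aryne partner, and the aryl anion can be quenched by a proton before it reaches the ester. The β-aryloxy ester sits in basic fluoride medium and can eliminate by E1cB, with loss of C2.
- After A1, the chlorine must be removed reductively in the presence of two trisubstituted alkenes and an aryl ketone, and the acetal must be cleaved with acid.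
- Step economy: with the multistep preparation of A3, the sequence is longer than the seven steps of the chosen plan.
- Mechanism: an anionic cascade stands against the neutral thermal sequence through 15, which keeps base away from C2.

Alternative 2: The cut is C4–C4a. Bromine–lithium exchange on the aryl bromide of the N-methoxy-N-methylamide A5 gives an aryllithium that adds to the amide carbonyl; the chelated tetrahedral intermediate collapses on work-up to A4.
- In its favour: regiochemistry is fixed by the position of bromine, which is more certain than a cycloaddition that relies on orbital polarization. Over-addition is blocked. A4 carries a robust silyl ether and can be isolated, which is better than the labile ether 17.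
- Against it here: A5 needs the benzylic C2–O aryl ether to be formed stereospecifically, in practice by a Mitsunobu inversion of an electron-rich benzylic β-hydroxy amide. Elimination to the cinnamamide and partial loss of configuration are both likely.
- The organolithium may also deprotonate C3 and expel the phenoxide, and the final desilylation needs buffered fluoride to spare C2.
- Step economy: about equal to the chosen plan.
- Structure: C2 is set and then inverted, whereas the chosen plan never breaks a bond to C2 after step 4.

Alternative 3: The cut is O1–C8a. The alkoxide of the β-hydroxy ketone A7 attacks the fluorine-bearing carbon, which is activated by the ortho ketone, and expels fluoride through a Meisenheimer intermediate to give A6 with retention at C2.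
- In its favour: it is the shortest route to ring C, one asymmetric aldol and one ring closure, and it uses no sulfur. In step count it equals or betters the chosen plan, and the ring closure is a well-known reaction type.
- Against it here: the reacting species is the alkoxide of a benzylic aldol, exactly the intermediate that undergoes retro-aldol cleavage and dehydration to the chalcone. Both erase C2.
- The alkoxy group para to the ketone weakens the activation of the fluoride, so stronger base or heat would be needed, and the flavanone formed can racemize in the same medium.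
- An enantioselective aldol of an aryl methyl ketone with an aromatic aldehyde is less general than the thioester aldol of step 4, and the acetal must still be removed with acid.
- Mechanism: it is simpler than the chosen plan, but it places a strong base on the stereocentre-bearing intermediate, which the chosen plan avoids.

Key step: step 7

Assumption: the (S)-BINOL–Ti(OiPr)4 Lewis acid is taken to direct a silyl nucleophile to the Si face of aldehyde 4, as this ligand antipode does in related allyl additions to aldehydes; if the sense were the opposite, (R)-BINOL would be used.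

Remark: 10, 12, 13 and 15 are carried as mixtures of epimers at sulfur; the sulfur centre is lost in step 7, so its configuration does not matter.

## Route

Step 1
Reactants: 1 3,5-dibromo-4-hydroxybenzaldehyde
Product: 2 3,5-dibromo-4-methoxybenzaldehyde
Conditions: MeI, K2CO3, DMF, rt
Reagents that add atoms: iodomethane, CI
Why: Williamson O-methylation of an acidic 2,6-dibromophenol; the ether is the spectator group of the target and keeps the phenol from interfering with the palladium coupling or cyclizing onto a prenyl group.

Step 2
Reactants: 2 3,5-dibromo-4-methoxybenzaldehyde; 3 prenylboronic acid pinacol ester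
Product: 4 4-methoxy-3,5-bis(3-methylbut-2-en-1-yl)benzaldehyde
Conditions: 3 (2.6 equiv), [PdCl2(IPent)(3-chloropyridine)] (4 mol%; IPent = 1,3-bis[2,6-di(pentan-3-yl)phenyl]imidazol-2-ylidene), aq. KOH, THF, 70 °C
Reagents that add atoms: none
Why: Double Suzuki–Miyaura coupling of an allylic boronate; oxidative addition of the electron-poor aryl bromide to zerovalent palladium is easy, and the bulky carbene ligand favours reductive elimination from the primary σ-allyl complex, so the linear prenyl group and not the 1,1-dimethylallyl isomer should be installed at both positions.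

Step 3
Reactants: 5 S-tert-butyl thioacetate
Product: 6 1-(tert-butylsulfanyl)-1-(trimethylsilyloxy)ethene
Conditions: LiN(iPr)2, THF, −78 °C; TMSCl, −78 °C to rt; distillation
Reagents that add atoms: chlorotrimethylsilane, C[Si](C)(C)Cl
Why: Kinetic enolization of the thioester and O-silylation of the enolate give the silyl ketene thioacetal, the nucleophile of the following Mukaiyama aldol reaction.

Step 4
Reactants: 4 4-methoxy-3,5-bis(3-methylbut-2-en-1-yl)benzaldehyde; 6 1-(tert-butylsulfanyl)-1-(trimethylsilyloxy)ethene
Product: 8 S-tert-butyl (3S)-3-hydroxy-3-[4-methoxy-3,5-bis(3-methylbut-2-en-1-yl)phenyl]propanethioate, via trimethylsilyl ether 7 (not isolated)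
Conditions: (S)-BINOL (20 mol%), Ti(OiPr)4 (20 mol%), 4 Å MS, Et2O, −20 °C; then 1 M HCl, THF, 0 °C
Reagents that add atoms: none
Why: Titanium–BINOL-catalysed enantioselective Mukaiyama aldol addition; the chiral Lewis acid binds the aldehyde, the ketene thioacetal attacks the Si face with silyl transfer to oxygen (7), and dilute acid frees the carbinol, so the future C2 is set as S by the ligand.

Step 5
Reactants: 8 S-tert-butyl (3S)-3-hydroxy-3-[4-methoxy-3,5-bis(3-methylbut-2-en-1-yl)phenyl]propanethioate; 9 methyl phenyl sulfoxide
Product: 10 (4S)-4-hydroxy-4-[4-methoxy-3,5-bis(3-methylbut-2-en-1-yl)phenyl]-1-(phenylsulfinyl)butan-2-one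
Conditions: 9 (3.5 equiv), LiN(iPr)2 (3.5 equiv), THF, −78 °C; add 8, −78 to −50 °C; aq. NH4Cl
Reagents that add atoms: none
Why: Claisen-type acylation of the α-sulfinyl carbanion by the thioester, the sulfur analogue of the chain extension of β-hydroxy esters with excess ester enolate; one equivalent forms the lithium alkoxide, one adds with loss of thiolate and one deprotonates the acidic β-keto sulfoxide, which shields it from further attack, and the carbinol centre is not involved.

Step 6
Reactants: 10 (4S)-4-hydroxy-4-[4-methoxy-3,5-bis(3-methylbut-2-en-1-yl)phenyl]-1-(phenylsulfinyl)butan-2-one; 11 N,N-dimethylformamide dimethyl acetal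
Product: 13 (2S)-2-[4-methoxy-3,5-bis(3-methylbut-2-en-1-yl)phenyl]-5-(phenylsulfinyl)-2,3-dihydro-4H-pyran-4-one, via enaminone 12 (not isolated)
Conditions: 11 (1.1 equiv), toluene, 0 °C to rt; then AcOH, 40 °C
Reagents that add atoms: none
Why: Aminomethylenation of the active methylene between the carbonyl and sulfinyl groups, then acid-promoted 6-endo conjugate addition of the hydroxyl to the enaminone and loss of dimethylamine, the ring closure by which δ-hydroxy-β-keto esters give 2,3-dihydropyran-4-ones; the carbinol C–O bond becomes O1–C2 with retention.

Step 7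
Reactants: 13 (2S)-2-[4-methoxy-3,5-bis(3-methylbut-2-en-1-yl)phenyl]-5-(phenylsulfinyl)-2,3-dihydro-4H-pyran-4-one; 14 (E)-1-methoxy-3-(trimethylsilyloxy)buta-1,3-diene
Product: 18 (2S)-7-hydroxy-2-[4-methoxy-3,5-bis(3-methylbut-2-en-1-yl)phenyl]chroman-4-one (target), via cis-fused sulfinyl cycloadduct 15 (not isolated), via 5-methoxy-5,8-dihydrochromanone 16 (not isolated), via trimethylsilyl ether 17 (not isolated)
Conditions: 14 (3 equiv), toluene, 90 °C; then 1 M HCl, THF, 0 °C to rt
Reagents that add atoms: none
Why: Normal-demand Diels–Alder reaction in which the CH2 terminus of the diene, its most nucleophilic carbon, bonds to C6 of 13 (the later C8a, β to both the carbonyl and the sulfinyl group) and the methoxy-bearing terminus bonds to C5 (the later C4a), so the siloxy carbon becomes C7. The closest known reaction type is the cycloaddition–aromatization of α-sulfinyl enones, sulfinylquinones and 3-acceptor-substituted chromones with 1-alkoxy-3-siloxy dienes. Ring A closes by an intermolecular suprafacial [4+2] annulation across the ring C alkene, which forms C8–C8a and C4a–C5 on one face and gives the cis-fused 15 with the sulfinyl group and H8a cis. At the reaction temperature the sulfoxide leaves by syn-elimination with H8a through a five-membered transition state to restore C4a=C8a (16), 1,4-loss of methanol from C5 and C8 aromatizes the ring (17), and dilute acid hydrolyses the aryl silyl ether to 18. The transient centres C4a, C5 and C8a of 15 are set by the suprafacial addition and the endo or exo approach, but none survives, so facial and endo/exo selectivity do not matter. The step needs regioselectivity, secured by the matched polarization of diene and doubly activated enone, and chemoselectivity for the ring alkene over the unactivated prenyl alkenes, which an electron-rich diene does not attack. No base is present and no bond to C2 is touched, so the configuration from step 4 is kept.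

## Compound list

1 | 3,5-dibromo-4-hydroxybenzaldehyde | Oc1c(Br)cc(C=O)cc1Br | starting material
2 | 3,5-dibromo-4-methoxybenzaldehyde | COc1c(Br)cc(C=O)cc1Br | intermediate
3 | prenylboronic acid pinacol ester | CC(C)=CCB1OC(C)(C)C(C)(C)O1 | starting material
4 | 4-methoxy-3,5-bis(3-methylbut-2-en-1-yl)benzaldehyde | COc1c(CC=C(C)C)cc(C=O)cc1CC=C(C)C | intermediate
5 | S-tert-butyl thioacetate | CC(=O)SC(C)(C)C | starting material
6 | 1-(tert-butylsulfanyl)-1-(trimethylsilyloxy)ethene | C=C(O[Si](C)(C)C)SC(C)(C)C | intermediate
7 | S-tert-butyl (3S)-3-[4-methoxy-3,5-bis(3-methylbut-2-en-1-yl)phenyl]-3-(trimethylsilyloxy)propanethioate | COc1c(CC=C(C)C)cc([C@@H](O[Si](C)(C)C)CC(=O)SC(C)(C)C)cc1CC=C(C)C | intermediate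
8 | S-tert-butyl (3S)-3-hydroxy-3-[4-methoxy-3,5-bis(3-methylbut-2-en-1-yl)phenyl]propanethioate | COc1c(CC=C(C)C)cc([C@@H](O)CC(=O)SC(C)(C)C)cc1CC=C(C)C | intermediate
9 | methyl phenyl sulfoxide (racemic) | CS(=O)c1ccccc1 | starting material
10 | (4S)-4-hydroxy-4-[4-methoxy-3,5-bis(3-methylbut-2-en-1-yl)phenyl]-1-(phenylsulfinyl)butan-2-one (both epimers at sulfur) | COc1c(CC=C(C)C)cc([C@@H](O)CC(=O)CS(=O)c2ccccc2)cc1CC=C(C)C | intermediate
11 | N,N-dimethylformamide dimethyl acetal | COC(OC)N(C)C | starting material
12 | (5S)-1-(dimethylamino)-5-hydroxy-5-[4-methoxy-3,5-bis(3-methylbut-2-en-1-yl)phenyl]-2-(phenylsulfinyl)pent-1-en-3-one (alkene geometry and sulfur configuration not defined) | COc1c(CC=C(C)C)cc([C@@H](O)CC(=O)C(=CN(C)C)S(=O)c2ccccc2)cc1CC=C(C)C | intermediate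
13 | (2S)-2-[4-methoxy-3,5-bis(3-methylbut-2-en-1-yl)phenyl]-5-(phenylsulfinyl)-2,3-dihydro-4H-pyran-4-one (both epimers at sulfur) | COc1c(CC=C(C)C)cc([C@@H]2CC(=O)C(S(=O)c3ccccc3)=CO2)cc1CC=C(C)C | intermediate
14 | (E)-1-methoxy-3-(trimethylsilyloxy)buta-1,3-diene | CO/C=C/C(=C)O[Si](C)(C)C | starting material
15 | (2S)-5-methoxy-2-[4-methoxy-3,5-bis(3-methylbut-2-en-1-yl)phenyl]-4a-(phenylsulfinyl)-7-(trimethylsilyloxy)-2,3,4a,5,8,8a-hexahydro-4H-chromen-4-one (cis ring fusion; mixture at C4a, C5, C8a and sulfur) | COc1c(CC=C(C)C)cc([C@@H]2CC(=O)C3(S(=O)c4ccccc4)C(OC)C=C(O[Si](C)(C)C)CC3O2)cc1CC=C(C)C | intermediate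
16 | (2S)-5-methoxy-2-[4-methoxy-3,5-bis(3-methylbut-2-en-1-yl)phenyl]-7-(trimethylsilyloxy)-2,3,5,8-tetrahydro-4H-chromen-4-one (mixture at C5) | COc1c(CC=C(C)C)cc([C@@H]2CC(=O)C3=C(CC(O[Si](C)(C)C)=CC3OC)O2)cc1CC=C(C)C | intermediate
17 | (2S)-2-[4-methoxy-3,5-bis(3-methylbut-2-en-1-yl)phenyl]-7-(trimethylsilyloxy)chroman-4-one | COc1c(CC=C(C)C)cc([C@@H]2CC(=O)c3ccc(O[Si](C)(C)C)cc3O2)cc1CC=C(C)C | intermediate
18 | (2S)-7-hydroxy-2-[4-methoxy-3,5-bis(3-methylbut-2-en-1-yl)phenyl]chroman-4-one | COc1c(CC=C(C)C)cc([C@@H]2CC(=O)c3ccc(O)cc3O2)cc1CC=C(C)C | target

## Step count and risk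

Total step count: 7. Longest linear sequence: 6 (steps 1, 2, 4, 5, 6, 7); step 3 is a one-step branch that supplies 6.

Step 7 (key step). Two processes are most likely to go wrong.
- Slow cycloaddition: O1 donates into the dienophile, and prolonged heating degrades the acid-sensitive diene.
- Misdirected elimination: in the adduct in which H5 is cis to sulfur, sulfoxide syn-elimination can run toward C5 instead of C8a. Methanol can then no longer be lost, and ring C may open.
- Fallback, from 13 and 14, returning at 18: ZnBr2 in CH2Cl2 at −40 °C, chelated between the sulfinyl and carbonyl oxygens, turns the annulation into a stepwise Mukaiyama–Michael addition and ring closure. Mild acid work-up removes methanol and the silyl group while sulfur is still in place. This should give (2S)-2-[4-methoxy-3,5-bis(3-methylbut-2-en-1-yl)phenyl]-4a-(phenylsulfinyl)-2,3,8,8a-tetrahydro-4H-chromene-4,7(4aH)-dione F1. In F1, C5 is sp2, so warming in toluene allows syn-elimination only toward C8a, and the resulting dienone is the keto tautomer of 18.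

Step 6. The amide acetal is also a dehydrating agent, so loss of water from the benzylic aldol to a styryl ketone may compete with aminomethylenation. An incomplete exchange of nitrogen for oxygen, or ionization at the electron-rich benzylic carbon under acid, would cost material or configuration.
- Fallback, from 4 and 14, returning at 13: a formal hetero-Diels–Alder reaction with (S)-BINOL/Ti(OiPr)4 gives the open-chain silyl aldol adduct F2, which closes with TFA at 0 °C to the dihydropyranone F3.
- I2/pyridine in CH2Cl2 iodinates the nucleophilic C5 without net addition to the prenyl alkenes, to give the iodo enone F4.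
- Coupling with thiophenol (Pd2(dba)3, Xantphos, iPr2NEt, dioxane, 60 °C) gives the phenylsulfanyl enone F5.
- NaIO4 in aqueous methanol oxidizes sulfur only and leads to 13.

Step 5. The carbanion may enolize the thioester instead of adding to it, and the lithium alkoxide may fragment by retro-aldol reaction on warming. Either lowers conversion.
- Fallback, from 8, returning at 10: silylation with TESCl and imidazole in DMF gives the triethylsilyl ether F6.
- Acylation of lithiated 9 (2.2 equiv) with F6 gives the silylated β-keto sulfoxide F7.
- AcOH/THF/water at rt removes the silyl group to give 10.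

Step 4. Facial selectivity may be insufficient, or of the wrong sense, on this hindered and fairly electron-rich aldehyde, and catalyst turnover may be slow.
- Fallback, from 4 and 5, returning at 8: an aldol addition of the lithium enolate of 5 (LiN(iPr)2, THF, −78 °C) gives the racemic hydroxy thioester F8.
- MnO2 in CH2Cl2 oxidizes the benzylic carbinol to the β-keto thioester F9.
- Asymmetric transfer hydrogenation with [RuCl(p-cymene)((S,S)-TsDPEN)] in HCO2H/Et3N reduces the aryl ketone to the (S)-carbinol 8. This catalyst antipode is known to give (S)-carbinols from aryl ketones, and the prenyl alkenes are not reduced.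

Step 2. Allyl transfer through the substituted carbon would give 1,1-dimethylallyl isomers, the second coupling next to the methoxy group may stall, and hydroxide may disproportionate the aldehyde in a Cannizzaro reaction.
- Fallback, from 2, returning at 4: the polarity of the coupling is reversed. Miyaura borylation (B2pin2, PdCl2(dppf), KOAc, dioxane, 90 °C) gives 4-methoxy-3,5-bis(4,4,5,5-tetramethyl-1,3,2-dioxaborolan-2-yl)benzaldehyde F10.
- Coupling of F10 with prenyl bromide (Pd(PPh3)4, K2CO3, THF/water, 60 °C) passes through a π-allyl complex of divalent palladium that is attacked at its unsubstituted terminus, so the linear prenyl groups of 4 result under weakly basic conditions.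

## Further compounds

F1 | step 7 | (2S)-2-[4-methoxy-3,5-bis(3-methylbut-2-en-1-yl)phenyl]-4a-(phenylsulfinyl)-2,3,8,8a-tetrahydro-4H-chromene-4,7(4aH)-dione | COc1c(CC=C(C)C)cc([C@@H]2CC(=O)C3(S(=O)c4ccccc4)C=CC(=O)CC3O2)cc1CC=C(C)C
F2 | step 6 | (1E,5S)-1-methoxy-5-[4-methoxy-3,5-bis(3-methylbut-2-en-1-yl)phenyl]-5-(trimethylsilyloxy)pent-1-en-3-one | COc1c(CC=C(C)C)cc([C@@H](O[Si](C)(C)C)CC(=O)/C=C/OC)cc1CC=C(C)C
F3 | step 6 | (2S)-2-[4-methoxy-3,5-bis(3-methylbut-2-en-1-yl)phenyl]-2,3-dihydro-4H-pyran-4-one | COc1c(CC=C(C)C)cc([C@@H]2CC(=O)C=CO2)cc1CC=C(C)C
F4 | step 6 | (2S)-5-iodo-2-[4-methoxy-3,5-bis(3-methylbut-2-en-1-yl)phenyl]-2,3-dihydro-4H-pyran-4-one | COc1c(CC=C(C)C)cc([C@@H]2CC(=O)C(I)=CO2)cc1CC=C(C)C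
F5 | step 6 | (2S)-2-[4-methoxy-3,5-bis(3-methylbut-2-en-1-yl)phenyl]-5-(phenylsulfanyl)-2,3-dihydro-4H-pyran-4-one | COc1c(CC=C(C)C)cc([C@@H]2CC(=O)C(Sc3ccccc3)=CO2)cc1CC=C(C)C
F6 | step 5 | S-tert-butyl (3S)-3-[4-methoxy-3,5-bis(3-methylbut-2-en-1-yl)phenyl]-3-(triethylsilyloxy)propanethioate | COc1c(CC=C(C)C)cc([C@@H](O[Si](CC)(CC)CC)CC(=O)SC(C)(C)C)cc1CC=C(C)C
F7 | step 5 | (4S)-4-[4-methoxy-3,5-bis(3-methylbut-2-en-1-yl)phenyl]-1-(phenylsulfinyl)-4-(triethylsilyloxy)butan-2-one | COc1c(CC=C(C)C)cc([C@@H](O[Si](CC)(CC)CC)CC(=O)CS(=O)c2ccccc2)cc1CC=C(C)C
F8 | step 4 | S-tert-butyl 3-hydroxy-3-[4-methoxy-3,5-bis(3-methylbut-2-en-1-yl)phenyl]propanethioate (racemic) | COc1c(CC=C(C)C)cc(C(O)CC(=O)SC(C)(C)C)cc1CC=C(C)C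
F9 | step 4 | S-tert-butyl 3-[4-methoxy-3,5-bis(3-methylbut-2-en-1-yl)phenyl]-3-oxopropanethioate | COc1c(CC=C(C)C)cc(C(=O)CC(=O)SC(C)(C)C)cc1CC=C(C)C
F10 | step 2 | 4-methoxy-3,5-bis(4,4,5,5-tetramethyl-1,3,2-dioxaborolan-2-yl)benzaldehyde | COc1c(B2OC(C)(C)C(C)(C)O2)cc(C=O)cc1B1OC(C)(C)C(C)(C)O1
A1 | alternative 1 | (2S)-5-chloro-7-(methoxymethoxy)-2-[4-methoxy-3,5-bis(3-methylbut-2-en-1-yl)phenyl]chroman-4-one | COc1c(CC=C(C)C)cc([C@@H]2CC(=O)c3c(Cl)cc(OCOC)cc3O2)cc1CC=C(C)C
A2 | alternative 1 | methyl (3S)-3-hydroxy-3-[4-methoxy-3,5-bis(3-methylbut-2-en-1-yl)phenyl]propanoate | COc1c(CC=C(C)C)cc([C@@H](O)CC(=O)OC)cc1CC=C(C)C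
A3 | alternative 1 | 3-chloro-5-(methoxymethoxy)-2-(trimethylsilyl)phenyl trifluoromethanesulfonate | COCOc1cc(Cl)c([Si](C)(C)C)c(OS(=O)(=O)C(F)(F)F)c1
A4 | alternative 2 | (2S)-2-[4-methoxy-3,5-bis(3-methylbut-2-en-1-yl)phenyl]-7-(triisopropylsilyloxy)chroman-4-one | COc1c(CC=C(C)C)cc([C@@H]2CC(=O)c3ccc(O[Si](C(C)C)(C(C)C)C(C)C)cc3O2)cc1CC=C(C)C
A5 | alternative 2 | (3S)-3-[2-bromo-5-(triisopropylsilyloxy)phenoxy]-N-methoxy-N-methyl-3-[4-methoxy-3,5-bis(3-methylbut-2-en-1-yl)phenyl]propanamide | COc1c(CC=C(C)C)cc([C@@H](Oc2cc(O[Si](C(C)C)(C(C)C)C(C)C)ccc2Br)CC(=O)N(C)OC)cc1CC=C(C)C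
A6 | alternative 3 | (2S)-7-(methoxymethoxy)-2-[4-methoxy-3,5-bis(3-methylbut-2-en-1-yl)phenyl]chroman-4-one | COc1c(CC=C(C)C)cc([C@@H]2CC(=O)c3ccc(OCOC)cc3O2)cc1CC=C(C)C
A7 | alternative 3 | (3S)-1-[2-fluoro-4-(methoxymethoxy)phenyl]-3-hydroxy-3-[4-methoxy-3,5-bis(3-methylbut-2-en-1-yl)phenyl]propan-1-one | COc1c(CC=C(C)C)cc([C@@H](O)CC(=O)c2ccc(OCOC)cc2F)cc1CC=C(C)C
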